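**Assumption:** the target is natural (+)-herboxidiene, numbered C1 (CO2H) to C19 (CH3), i.e. 3R,6S,7S,12S,14R,15R,16R,17R,18R, 8E,10E. Stereochemical outcomes below are derived from standard transition-state models, not from experiment.

## Retrosynthetic overview

1. Epoxide (second ring, formed last): C18–OH-directed vanadium epoxidation of the C14=C15 alkene.
2. Tetrahydropyran (first ring, formed late on the intact polyene): oxa-Michael closure (O–C3), preceded by B-alkyl Suzuki coupling (C3–C4) and anti-crotylation of a dienal (C6–C7).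
3. Diene: two iterative Wittig homologations of a C11 aldehyde. There is no sp2–sp2 cross-coupling and no Julia union.
4. Key step: Ireland–Claisen rearrangement (C12–C13 bond) that relays the C15 carbinol chirality to C12 and creates the E-C14=C15 alkene. Its propionate ester is installed by an Evans–Tishchenko reduction that also sets C17.
5. C15–C19 stereotriad: anti-aldol of the (R)-lactate-derived ethyl ketone with methacrolein.

## Route

**Step 1**
Reactants: 1, methyl (R)-lactate
Product: 2, (R)-2-hydroxy-N-methoxy-N-methylpropanamide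
Conditions: MeNH(OMe)·HCl, i-PrMgCl, THF, −20 → 0 °C
Reagents that add atoms: N,O-dimethylhydroxylamine hydrochloride, CNOC.Cl
Why: Weinreb amide formation by magnesium-amide aminolysis of the ester; the lactate stereocentre (future C18) is not touched.

**Step 2**
Reactants: 2
Product: 3, (R)-2-hydroxypentan-3-one
Conditions: EtMgBr (3 equiv), THF, 0 °C → rt; aq NH4Cl
Reagents that add atoms: ethylmagnesium bromide, CC[Mg]Br
Why: Weinreb ketone synthesis; the chelated tetrahedral intermediate stops over-addition and the magnesium alkoxide shields the α-centre from enolisation.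

**Step 3**
Reactants: 3
Product: 4, (R)-3-oxopentan-2-yl benzoate
Conditions: Bz2O, i-Pr2NEt, DMAP (cat.), CH2Cl2, rt
Reagents that add atoms: benzoic anhydride, O=C(OC(=O)c1ccccc1)c1ccccc1
Why: DMAP-catalysed acylation; the benzoate is both the aldol control element and the only protecting group in the route.

**Step 4**
Reactants: 4; 5, methacrolein
Product: 6, (2R,4S,5R)-5-hydroxy-4,6-dimethyl-3-oxohept-6-en-2-yl benzoate (C18 R, C16, C15 R)
Conditions: c-Hex2BCl, Me2NEt, Et2O, −78 → 0 °C; then 5, −78 → −20 °C; H2O2, MeOH, pH 7 buffer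
Reagents that add atoms: none other than reactant 5 (C=C(C)C=O)
Why: Paterson boron anti-aldol; the E-enol borinate reacts through a chair TS in which the benzoate carbonyl hydrogen-bonds the formyl H and A(1,3) strain fixes the α'-centre, giving the 15,16-anti adduct with C16-Me and C18-O syn (expected dr > 95:5).

**Step 5**
Reactants: 6; 7, propanal
Product: 8, (2R,3R,4R,5R)-3-hydroxy-4,6-dimethyl-5-(propanoyloxy)hept-6-en-2-yl benzoate
Conditions: SmI2 (0.3 equiv, pre-mixed with EtCHO to generate Sm(III)), EtCHO (8 equiv), THF, −10 °C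
Reagents that add atoms: none other than reactant 7 (CCC=O)
Why: Evans–Tishchenko reduction; intramolecular hydride transfer from the Sm(III)-bound propanal hemiacetal of the C15–OH through a chair TS gives the 1,3-anti C17 carbinol (17R) and leaves the C15 oxygen as the propionate needed for step 7.

**Step 6**
Reactants: 8
Product: 9, (2R,3R,4S,5R)-3-methoxy-4,6-dimethyl-5-(propanoyloxy)hept-6-en-2-yl benzoate
Conditions: Me3OBF4, Proton-sponge, 4 Å MS, CH2Cl2, 0 °C → rt
Reagents that add atoms: trimethyloxonium tetrafluoroborate, C[O+](C)C.F[B-](F)(F)F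
Why: Meerwein-salt O-methylation under non-basic conditions methylates the hindered C17–OH without 1,2- or 1,3-acyl migration of the flanking esters.

**Step 7 (key step)**
Reactants: 9
Product: 10, (2S,4E,6S,7R,8R)-8-(benzoyloxy)-7-methoxy-2,4,6-trimethylnon-4-enoic acid (C11 acid, 12S, E-C14=C15)
Conditions: LDA, THF, −78 °C; TMSCl/Et3N; −78 → 50 °C; 1 M HCl
Reagents that add atoms: none
Why: Ireland–Claisen rearrangement; kinetic LDA/THF enolisation gives the (E)-silyl ketene acetal (Me cis to the allylic oxygen, so axial), and a chair TS with the C16 chain equatorial on the (15R) carbon gives the E-trisubstituted alkene and 12S (dr about 9:1, limited by ketene acetal geometry).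

**Step 8**
Reactants: 10
Product: 11, (2R,3R,4S,5E,8S)-9-hydroxy-3-methoxy-4,6,8-trimethylnon-5-en-2-yl benzoate
Conditions: i-BuOCOCl, N-methylmorpholine, THF, −15 °C; then NaBH4, H2O, 0 °C
Reagents that add atoms: none
Why: mixed-anhydride activation followed by borohydride reduction converts only the acid to the primary alcohol, sparing the benzoate and the alkene.

**Step 9**
Reactants: 11
Product: 12, (2R,3R,4S,5E,8S)-3-methoxy-4,6,8-trimethyl-9-oxonon-5-en-2-yl benzoate
Conditions: Dess–Martin periodinane, NaHCO3, CH2Cl2, 0 °C → rt (used crude)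
Reagents that add atoms: none
Why: buffered Dess–Martin oxidation gives the α-methyl aldehyde without epimerising C12.

**Step 10**
Reactants: 12; 13, (triphenylphosphoranylidene)acetaldehyde
Product: 14, (2R,3R,4S,5E,8S,9E)-3-methoxy-4,6,8-trimethyl-11-oxoundeca-5,9-dien-2-yl benzoate
Conditions: toluene, 80 °C
Reagents that add atoms: none other than reactant 13
Why: Wittig olefination with a formyl-stabilised ylide gives the E-C10=C11 enal; the ylide is too weakly basic to epimerise C12 and the conjugated product reacts more slowly than 12.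

**Step 11**
Reactants: 14; 15, 2-(triphenylphosphoranylidene)propanal
Product: 16, (2R,3R,4S,5E,8S,9E,11E)-3-methoxy-4,6,8,12-tetramethyl-13-oxotrideca-5,9,11-trien-2-yl benzoate
Conditions: toluene, 100 °C
Reagents that add atoms: none other than reactant 15
Why: second stabilised-ylide Wittig reaction installs the E-trisubstituted C8=C9 alkene (thermodynamic E preference, typically > 20:1) and the C7 aldehyde.

**Step 12**
Reactants: 16; 17, trans-2-butene (converted in situ to (E)-crotyl-B(Ipc)2)
Product: 18, (2R,3R,4S,5E,8S,9E,11E,13S,14S)-13-hydroxy-3-methoxy-4,6,8,12,14-pentamethylhexadeca-5,9,11,15-tetraen-2-yl benzoate (6S,7S in herboxidiene numbering)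
Conditions: 17, KOt-Bu, n-BuLi, THF, −78 → −50 °C; (−)-Ipc2BOMe (from (+)-α-pinene); BF3·OEt2; then 16, −78 °C; NaBO3·4H2O workup
Reagents that add atoms: none other than reactant 17 (C/C=C/C)
Why: Brown asymmetric crotylboration; the chair TS of the E-crotylborane gives the 6,7-anti relationship and the (+)-α-pinene-derived reagent attacks the si face of the enal to give 7S under reagent control.

**Step 13**
Reactants: 18; 19, ethyl (Z)-3-iodoacrylate
Product: 20, ethyl (2Z,6S,7S,8E,10E,12S,14E,16S,17R,18R)-18-(benzoyloxy)-7-hydroxy-17-methoxy-6,8,12,14,16-pentamethylnonadeca-2,8,10,14-tetraenoate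
Conditions: 9-BBN (2.5 equiv), THF, 0 °C → rt; then 19, Pd(dppf)Cl2, AsPh3, Cs2CO3, DMF/H2O, rt
Reagents that add atoms: none other than reactant 19
Why: 9-BBN hydroborates only the monosubstituted terminal alkene (the first equivalent is consumed as the C7 borinate), and B-alkyl Suzuki–Miyaura coupling with retention of the iodoacrylate geometry forges C3–C4.

**Step 14 (tetrahydropyran formation)**
Reactants: 20
Product: 21, ethyl 2-[(2R,5S,6S)-6-[(2E,4E,6S,8E,10S,11R,12R)-12-(benzoyloxy)-11-methoxy-6,8,10-trimethyltrideca-2,4,8-trien-2-yl]-5-methyloxan-2-yl]acetate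
Conditions: KOt-Bu (0.3 equiv), THF, −20 → 0 °C
Reagents that add atoms: none
Why: intramolecular oxa-Michael addition (6-exo); both the kinetic preference of Z-enoates and reversible equilibration converge on the all-equatorial 2,6-cis ring, setting 3R from the fixed C6/C7 centres.

**Step 15**
Reactants: 21
Product: 22, 2-[(2R,5S,6S)-6-[(2E,4E,6S,8E,10S,11R,12R)-12-hydroxy-11-methoxy-6,8,10-trimethyltrideca-2,4,8-trien-2-yl]-5-methyloxan-2-yl]acetic acid
Conditions: LiOH·H2O (excess), THF/MeOH/H2O, 45 °C; then pH 4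
Reagents that add atoms: lithium hydroxide / water, [Li+].[OH-] (one O of the CO2H)
Why: saponification of the ethyl ester and the secondary benzoate by acyl–oxygen cleavage, so C18 keeps its configuration; the carboxylate is too poor an acceptor for retro-Michael opening.

**Step 16 (epoxide formation)**
Reactants: 22
Product: 23, herboxidiene
Conditions: VO(acac)2 (10 mol%), t-BuOOH (decane), CH2Cl2, −15 °C
Reagents that add atoms: tert-butyl hydroperoxide, CC(C)(C)OO
Why: hydroxyl-directed vanadium epoxidation; the V(V) alkoxide of the bishomoallylic C18–OH delivers oxygen to the trisubstituted alkene through a chair-like TS that minimises A(1,3) strain at C16, expected to give the (14R,15R)-epoxide and leave the non-directed diene untouched.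

## Compound list

1 | methyl (R)-lactate | C[C@@H](O)C(=O)OC | starting material
2 | (R)-2-hydroxy-N-methoxy-N-methylpropanamide | C[C@@H](O)C(=O)N(C)OC | intermediate
3 | (R)-2-hydroxypentan-3-one | C[C@@H](O)C(=O)CC | intermediate
4 | (R)-3-oxopentan-2-yl benzoate | C[C@@H](OC(=O)c1ccccc1)C(=O)CC | intermediate
5 | methacrolein | CC(=C)C=O | starting material
6 | (2R,4S,5R)-5-hydroxy-4,6-dimethyl-3-oxohept-6-en-2-yl benzoate | C[C@@H](OC(=O)c1ccccc1)C(=O)[C@@H](C)[C@@H](O)C(C)=C | intermediate
7 | propanal | CCC=O | starting material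
8 | (2R,3R,4R,5R)-3-hydroxy-4,6-dimethyl-5-(propanoyloxy)hept-6-en-2-yl benzoate | C[C@@H](OC(=O)c1ccccc1)[C@H](O)[C@@H](C)[C@@H](OC(=O)CC)C(C)=C | intermediate
9 | (2R,3R,4S,5R)-3-methoxy-4,6-dimethyl-5-(propanoyloxy)hept-6-en-2-yl benzoate | C[C@@H](OC(=O)c1ccccc1)[C@H](OC)[C@@H](C)[C@@H](OC(=O)CC)C(C)=C | intermediate
10 | (2S,4E,6S,7R,8R)-8-(benzoyloxy)-7-methoxy-2,4,6-trimethylnon-4-enoic acid | C[C@@H](OC(=O)c1ccccc1)[C@H](OC)[C@@H](C)/C=C(\C)C[C@H](C)C(=O)O | intermediate
11 | (2R,3R,4S,5E,8S)-9-hydroxy-3-methoxy-4,6,8-trimethylnon-5-en-2-yl benzoate | C[C@@H](OC(=O)c1ccccc1)[C@H](OC)[C@@H](C)/C=C(\C)C[C@H](C)CO | intermediate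
12 | (2R,3R,4S,5E,8S)-3-methoxy-4,6,8-trimethyl-9-oxonon-5-en-2-yl benzoate | C[C@@H](OC(=O)c1ccccc1)[C@H](OC)[C@@H](C)/C=C(\C)C[C@H](C)C=O | intermediate
13 | (triphenylphosphoranylidene)acetaldehyde | O=CC=P(c1ccccc1)(c1ccccc1)c1ccccc1 | starting material
14 | (2R,3R,4S,5E,8S,9E)-3-methoxy-4,6,8-trimethyl-11-oxoundeca-5,9-dien-2-yl benzoate | C[C@@H](OC(=O)c1ccccc1)[C@H](OC)[C@@H](C)/C=C(\C)C[C@H](C)/C=C/C=O | intermediate
15 | 2-(triphenylphosphoranylidene)propanal | CC(C=O)=P(c1ccccc1)(c1ccccc1)c1ccccc1 | starting material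
16 | (2R,3R,4S,5E,8S,9E,11E)-3-methoxy-4,6,8,12-tetramethyl-13-oxotrideca-5,9,11-trien-2-yl benzoate | C[C@@H](OC(=O)c1ccccc1)[C@H](OC)[C@@H](C)/C=C(\C)C[C@H](C)/C=C/C=C(\C)C=O | intermediate
17 | trans-2-butene | C/C=C/C | starting material
18 | (2R,3R,4S,5E,8S,9E,11E,13S,14S)-13-hydroxy-3-methoxy-4,6,8,12,14-pentamethylhexadeca-5,9,11,15-tetraen-2-yl benzoate | C[C@@H](OC(=O)c1ccccc1)[C@H](OC)[C@@H](C)/C=C(\C)C[C@H](C)/C=C/C=C(\C)[C@@H](O)[C@@H](C)C=C | intermediate
19 | ethyl (Z)-3-iodoacrylate | CCOC(=O)/C=C\I | starting material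
20 | ethyl (2Z,6S,7S,8E,10E,12S,14E,16S,17R,18R)-18-(benzoyloxy)-7-hydroxy-17-methoxy-6,8,12,14,16-pentamethylnonadeca-2,8,10,14-tetraenoate | C[C@@H](OC(=O)c1ccccc1)[C@H](OC)[C@@H](C)/C=C(\C)C[C@H](C)/C=C/C=C(\C)[C@@H](O)[C@@H](C)CC/C=C\C(=O)OCC | intermediate
21 | ethyl 2-[(2R,5S,6S)-6-[(2E,4E,6S,8E,10S,11R,12R)-12-(benzoyloxy)-11-methoxy-6,8,10-trimethyltrideca-2,4,8-trien-2-yl]-5-methyloxan-2-yl]acetate | C[C@@H](OC(=O)c1ccccc1)[C@H](OC)[C@@H](C)/C=C(\C)C[C@H](C)/C=C/C=C(\C)[C@H]1O[C@@H](CC(=O)OCC)CC[C@@H]1C | intermediate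
22 | 2-[(2R,5S,6S)-6-[(2E,4E,6S,8E,10S,11R,12R)-12-hydroxy-11-methoxy-6,8,10-trimethyltrideca-2,4,8-trien-2-yl]-5-methyloxan-2-yl]acetic acid | C[C@@H](O)[C@H](OC)[C@@H](C)/C=C(\C)C[C@H](C)/C=C/C=C(\C)[C@H]1O[C@@H](CC(=O)O)CC[C@@H]1C | intermediate
23 | herboxidiene | CO[C@H]([C@@H](C)[C@H]1O[C@]1(C)C[C@H](C)/C=C/C=C(\C)[C@H]1O[C@@H](CC(=O)O)CC[C@@H]1C)[C@@H](C)O | target

## Summary

Total step count: 16.
Longest linear sequence: 16 steps from methyl (R)-lactate; the route is fully linear and all other inputs are commercial.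

Three steps most likely to fail:

1. **Step 7 (Ireland–Claisen).** The C12 ratio is capped by the E/Z ketene acetal ratio, and the benzoate is exposed to LDA. Fallback: use an aliphatic Claisen rearrangement instead. O-allylate the C15 carbinol, isomerise with KOt-Bu/DMSO to the geometrically pure (Z)-1-propenyl ether (Me cis to O, so axial in the same chair), and rearrange thermally. This gives aldehyde 12 directly with 12S and removes steps 8–9.

2. **Step 5 (Evans–Tishchenko on an α'-benzoyloxy ketone).** Sm(II) could cleave the α-benzoate reductively, and Sm(III) alkoxides could cause acyl migration. Fallback: separate the two events. Reduce with Me4NBH(OAc)3 (Evans–Saksena, same 15,17-anti outcome) to the diol, then propionylate the less hindered allylic C15–OH selectively (EtCOCl, collidine, −78 °C) before methylating C17–OH.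

3. **Step 13 (hydroboration / B-alkyl Suzuki with a free C7–OH, a diene and a β-iodoacrylate).** Risks are incomplete chemoselectivity, slow transmetalation, and addition–elimination on the iodoacrylate. Fallback: build C3–C1 by carbonyl olefination instead of sp3–sp2 coupling. Rh-catalysed linear hydroformylation of the terminal alkene of 18 gives the C3 lactol, and Ph3P=CHCO2Et then opens it and triggers in situ oxa-Michael closure to the same 2,6-cis tetrahydropyran.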